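**Target:** (13S)-13-hydroxy-1-(2,4,6-trihydroxyphenyl)hexadecan-1-one (13), made in seven steps by an iridium-catalysed allylation of a primary alcohol that forms C13–C14 and sets C13.

## Analysis of the target

Compound 13 has one benzene ring (ring A) with three hydroxyl groups and, between two of them, an unbranched sixteen-carbon acyl chain numbered from the ketone carbon C1 to the methyl carbon C16. C2 to C12 are eleven methylene groups, C13 is a secondary carbinol and the only stereocentre, and C14 to C16 form an n-propyl end. At C13 the priorities are OH, then the long chain, then propyl, and the SMILES corresponds to the S descriptor. The centre is eleven methylenes away from any other functional group, so no substrate control is available and its configuration must come from a reagent or catalyst. The sensitive part is the acylated trihydroxyphenyl head: the free ring is acidic, easily oxidised and nucleophilic at carbon, so the three phenols stay masked until the last step, and the aryl ketone must survive whatever removes the masks. The difficulty is the stereocentre itself, because its two carbon substituents are unbranched alkyl chains that differ only beyond the third atom, so an enantioselective reduction of a C13 ketone would have little to distinguish. The strategy rests on the propyl group C14–C16, which is a saturated allyl group: C13–C14 and the C13 configuration can be created together by adding an allyl unit to a C13 carbonyl that bears hydrogen on one side and the chain on the other. That carbonyl can be generated in the flask from a primary alcohol, and the olefin left by the allyl group disappears in the same hydrogenation that frees ring A.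

## Retrosynthetic reasoning

**13 from 12.** No skeletal bond is cut. The three phenols are traced back to benzyl ethers and the propyl end to an allyl group, giving 12. Benzyl is chosen because its hydrogenolysis and the saturation of C15=C16 are one operation, so the olefin costs no step. The forward reaction must leave the C1 ketone and the C13 carbinol untouched. On saturation the descriptor changes from R in 12 to S in 13 without any change at the centre, because allyl outranks the long chain but propyl does not.

**12 from 9 and 10.** The C13–C14 bond is cut. This is the only bond whose formation can also create the stereocentre from a carbonyl with two clearly different substituents (H and chain), and the fragment set free is exactly the three-carbon unit of 10. The carbonyl partner is taken one oxidation level lower, as the primary alcohol 9, so that the sensitive keto aldehyde 11 only exists transiently and no stoichiometric chiral reagent, oxidant or reductant is needed. The forward reaction must differentiate the aldehyde faces by the catalyst alone, dehydrogenate only the primary carbinol, and ignore the C1 ketone.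

**9 from 8 and 7.** These are functional-group changes. The C13 hydroxyl is carried as a silyl ether (8) through the steps that use a carbanion and an oxidant, and the C1 ketone is taken back to the carbinol 7. Oxidation comes before desilylation so that only one free hydroxyl is present when the oxidant is used.

**7 from 3 and 5 via 6.** The C1–C2 bond is cut, next to ring A. This separates the aromatic head from the whole linear C12 chain. The aldehyde 3 has no α-hydrogen and is a clean electrophile for the Grignard reagent 6. A cut further along the chain would place a bond between two unfunctionalised methylenes and gain nothing.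

**3 from 1 via 2.** The bond between ring A and the formyl carbon is cut. The arene 1 already carries the three benzyl ethers, and its three free ring positions are equivalent and strongly activated, so an electrophilic formylation can give only one regioisomer. The iminium salt 2 that forms first deactivates the ring against a second attack and is hydrolysed to 3 on work-up.

**5 from 4.** This is a protecting step on a commercial material: silylation of 4 so that its bromide can be converted into 6.

## Alternatives that were turned down

**Alternative 1: hydroacylation forming C1–C2.** The C1–C2 bond would be made by adding the formyl C–H of 2-hydroxy-4,6-bis(methoxymethoxy)benzaldehyde A2 across the terminal olefin of (S)-tert-butyldimethyl(pentadec-14-en-4-yloxy)silane A3. The catalyst would be [Rh(cod)Cl]2 with a bulky phosphoramidite and K3PO4, the free ortho phenol acting as directing group, and the product would be the ketone A1.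
- For it: the aryl ketone appears directly at the right oxidation level, there is no stoichiometric organometallic reagent, the route is convergent, and one acidic step would remove all protecting groups from A1. On atom economy and on avoiding the carbinol-to-ketone adjustment it is stronger than the chosen route.
- Against it: the stereocentre is not addressed, so A3 must be made enantiopure by a separate sequence that needs its own asymmetric C–C or C–O bond formation. The second ortho substituent of A2 crowds the acyl rhodium hydride, which makes the required linear selectivity and the suppression of olefin migration along the long chain of A3 less secure than with simple salicylaldehydes.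
- Comparison: the chosen route creates the only stereocentre in the same step as a skeletal bond, on the assembled chain, from achiral commercial materials.

**Alternative 2: electrochemical decarboxylative coupling at C11–C12.** The C11–C12 bond would be formed by reductive coupling of the two redox-active esters A5 (aryl keto acid part, C1–C11) and A6 (C12–C16 with the silyloxy group) at a silver-coated cathode with NiCl2·glyme and a terpyridine-type ligand, giving A4.
- For it: the stereocentre of A6 comes from a β-hydroxy acid, a pattern for which very reliable asymmetric methods exist, and on that point it is stronger than the chosen route. The coupling is also modular.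
- Against it: both radicals are primary and unstabilised, so nothing in the structures favours cross-coupling over the two homodimers. The radical from A6 has the silyloxy group on the β-carbon, which opens β-elimination at nickel. The aryl ketone and benzyl ethers must survive the cathode. Each ester needs its own multistep preparation, and C11–C12 has no functional handle in 13, so the cut does not simplify the molecule.
- Comparison: the chosen route is shorter and its key bond is formed by a polar, closed transition state and not by statistical radical pairing.

**Alternative 3: nickel hydride coupling at C12–C13.** The C12–C13 bond and the stereocentre would be formed together by hydrometallation of the terminal olefin A8 and enantioconvergent coupling with racemic 1-bromobutyl benzoate A9, using NiBr2·glyme, a chiral bis(oxazoline), a hydrosilane and K3PO4, to give the benzoate A7.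
- For it: like the chosen route it builds bond and stereocentre in one catalytic step. A8 needs no hydroxyl protection, so its precursor is about two steps shorter, and even with the extra ester cleavage the route is at least as short overall.
- Against it: the catalyst must distinguish n-propyl from the incoming unbranched chain at the C13 radical, with the benzoyloxy group as the only handle. The nickel hydride can migrate along the chain of A8 and the hydrosilane can reduce the ketone. A9 is a hydrolytically labile α-halo ester. A7 needs a separate benzoate cleavage before hydrogenolysis.
- Comparison: the chosen route offers a stable, inexpensive allyl donor, a redox-neutral addition to a C=O group with a well-defined chair transition state, and a fallback (reagent-controlled allylation of the same aldehyde) that keeps the disconnection.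

Key step: step 6

**Assumption (chemistry):** the (S)-configured biaryl bisphosphine is taken to deliver the (13R)-homoallylic alcohol from an unbranched aliphatic aldehyde. If a Mosher ester analysis of 12 shows the opposite sense, the ligand antipode is used with nothing else changed.

**Assumption (materials):** 1,3,5-tris(benzyloxy)benzene 1 (phloroglucinol tribenzyl ether) is taken as a catalogue compound.

## Route

Step 1
Reactants: 1 1,3,5-tris(benzyloxy)benzene
Product: 3 2,4,6-tris(benzyloxy)benzaldehyde, via iminium salt 2 (not isolated)
Conditions: POCl3, DMF, 0 °C to rt; then aq. NaOAc, rt
Reagents that add atoms: N,N-dimethylformamide (DMF), CN(C)C=O; water, O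
Why: Vilsmeier–Haack formylation in which POCl3 converts DMF into the chloroiminium electrophile, which attacks one of the three equivalent, doubly ortho-activated ring positions of 1 to give the iminium salt 2, and aqueous acetate hydrolyses 2 to the aldehyde 3; the iminium group deactivates the ring, so a second formylation should not compete.

Step 2
Reactants: 4 12-bromododecan-1-ol
Product: 5 (12-bromododecyloxy)(tert-butyl)dimethylsilane
Conditions: TBSCl, imidazole, CH2Cl2, 0 °C to rt
Reagents that add atoms: tert-butyldimethylsilyl chloride (TBSCl), CC(C)(C)[Si](C)(C)Cl
Why: Standard silylation of a primary alcohol with imidazole as base and nucleophilic catalyst; the silyl ether removes the acidic hydroxyl so that the bromide can be converted into a Grignard reagent.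

Step 3
Reactants: 5 (12-bromododecyloxy)(tert-butyl)dimethylsilane; 3 2,4,6-tris(benzyloxy)benzaldehyde
Product: 7 13-(tert-butyldimethylsilyloxy)-1-[2,4,6-tris(benzyloxy)phenyl]tridecan-1-ol (racemic at C1), via Grignard reagent 6 (not isolated)
Conditions: Mg, I2 (cat.), THF, 50 °C; then 3, THF, 0 °C to rt; aq. NH4Cl
Reagents that add atoms: none
Why: Magnesium insertion into the primary C–Br bond gives 6, which adds to the non-enolisable aldehyde 3 (Grignard addition) and forms C1–C2; silyl and benzyl ethers are inert, and the C1 carbinol centre is formed as a racemate that is removed by oxidation in step 4.

Step 4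
Reactants: 7 13-(tert-butyldimethylsilyloxy)-1-[2,4,6-tris(benzyloxy)phenyl]tridecan-1-ol
Product: 8 13-(tert-butyldimethylsilyloxy)-1-[2,4,6-tris(benzyloxy)phenyl]tridecan-1-one
Conditions: Dess–Martin periodinane, pyridine, CH2Cl2, 0 °C to rt
Reagents that add atoms: none
Why: Dess–Martin oxidation of a secondary benzylic alcohol to the aryl ketone; pyridine buffers the acetic acid released so that the electron-rich carbinol does not ionise, and the silyl and benzyl ethers are not touched.

Step 5
Reactants: 8 13-(tert-butyldimethylsilyloxy)-1-[2,4,6-tris(benzyloxy)phenyl]tridecan-1-one
Product: 9 13-hydroxy-1-[2,4,6-tris(benzyloxy)phenyl]tridecan-1-one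
Conditions: HF·pyridine, pyridine, THF, 0 °C to rt
Reagents that add atoms: none
Why: Fluoride cleavage of a primary tert-butyldimethylsilyl ether, driven by the strong Si–F bond; benzyl ethers and the hindered ketone should not react under these buffered conditions.

Step 6
Reactants: 9 13-hydroxy-1-[2,4,6-tris(benzyloxy)phenyl]tridecan-1-one; 10 allyl acetate
Product: 12 (13R)-13-hydroxy-1-[2,4,6-tris(benzyloxy)phenyl]hexadec-15-en-1-one, via transient aldehyde 11 (not isolated)
Conditions: [Ir(cod)Cl]2 (2.5 mol%), (S)-Cl,MeO-BIPHEP (5 mol%), 4-chloro-3-nitrobenzoic acid (10 mol%), Cs2CO3 (20 mol%), allyl acetate (5 equiv), THF, 100 °C, sealed tube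
Reagents that add atoms: none
Why: This is a transfer-hydrogenative carbonyl allylation run from the alcohol oxidation level (Krische allylation), a reaction type established for unbranched aliphatic primary alcohols. [Ir(cod)Cl]2, the bisphosphine, 4-chloro-3-nitrobenzoic acid and 10 should assemble in the flask into an ortho-cyclometallated π-allyl C,O-benzoate complex of trivalent iridium. Its alkoxide with 9 undergoes β-hydride elimination to the transient aldehyde 11 and an iridium hydride; Cs2CO3 removes the acid from the hydride and the resulting monovalent iridium species adds 10 oxidatively to regenerate the allyl complex, so no oxidant, reductant or allylmetal reagent is needed. The σ-allyl form then adds to 11 through a closed six-membered chair transition state with the aldehyde chain equatorial, which forms C13–C14; no ring is closed. The new C13 stereocentre is controlled by the catalyst alone, and the (S)-configured ligand is expected to expose the aldehyde face that leads to the (13R) alcohol. The step needs chemoselectivity for the primary carbinol: the C1 ketone lies between two ortho benzyloxy groups and is at the ketone level, which this allyl complex does not attack and the hydride should not reduce, and the homoallylic alcohol 12 is shielded from re-oxidation by coordination of its olefin to iridium. Benzyl ethers are inert and the only by-product is acetic acid.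

Step 7
Reactants: 12 (13R)-13-hydroxy-1-[2,4,6-tris(benzyloxy)phenyl]hexadec-15-en-1-one
Product: 13 (13S)-13-hydroxy-1-(2,4,6-trihydroxyphenyl)hexadecan-1-one
Conditions: H2 (1 atm), 10% Pd/C, EtOAc/MeOH, rt
Reagents that add atoms: none
Why: Heterogeneous hydrogenation saturates the terminal olefin and hydrogenolysis cleaves the three benzylic C–O bonds in the same operation, releasing toluene; the C13 carbinol is not benzylic and its configuration is retained, the descriptor changing from R to S only because propyl ranks below the long chain. The electron-rich, internally hydrogen-bonded aryl ketone should resist reduction at one atmosphere.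

## Compound list

1 | 1,3,5-tris(benzyloxy)benzene | c1ccc(COc2cc(OCc3ccccc3)cc(OCc3ccccc3)c2)cc1 | starting material
2 | [2,4,6-tris(benzyloxy)benzylidene]dimethyliminium chloride (formed in the flask, not isolated) | C[N+](C)=Cc1c(OCc2ccccc2)cc(OCc2ccccc2)cc1OCc1ccccc1.[Cl-] | intermediate
3 | 2,4,6-tris(benzyloxy)benzaldehyde | O=Cc1c(OCc2ccccc2)cc(OCc2ccccc2)cc1OCc1ccccc1 | intermediate
4 | 12-bromododecan-1-ol | OCCCCCCCCCCCCBr | starting material
5 | (12-bromododecyloxy)(tert-butyl)dimethylsilane | CC(C)(C)[Si](C)(C)OCCCCCCCCCCCCBr | intermediate
6 | [12-(tert-butyldimethylsilyloxy)dodecyl]magnesium bromide (formed in the flask, not isolated) | CC(C)(C)[Si](C)(C)OCCCCCCCCCCCC[Mg]Br | intermediate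
7 | 13-(tert-butyldimethylsilyloxy)-1-[2,4,6-tris(benzyloxy)phenyl]tridecan-1-ol (racemic at C1) | CC(C)(C)[Si](C)(C)OCCCCCCCCCCCCC(O)c1c(OCc2ccccc2)cc(OCc2ccccc2)cc1OCc1ccccc1 | intermediate
8 | 13-(tert-butyldimethylsilyloxy)-1-[2,4,6-tris(benzyloxy)phenyl]tridecan-1-one | CC(C)(C)[Si](C)(C)OCCCCCCCCCCCCC(=O)c1c(OCc2ccccc2)cc(OCc2ccccc2)cc1OCc1ccccc1 | intermediate
9 | 13-hydroxy-1-[2,4,6-tris(benzyloxy)phenyl]tridecan-1-one | OCCCCCCCCCCCCC(=O)c1c(OCc2ccccc2)cc(OCc2ccccc2)cc1OCc1ccccc1 | intermediate
10 | allyl acetate | C=CCOC(C)=O | starting material
11 | 13-oxo-13-[2,4,6-tris(benzyloxy)phenyl]tridecanal (formed in the flask, not isolated) | O=CCCCCCCCCCCCC(=O)c1c(OCc2ccccc2)cc(OCc2ccccc2)cc1OCc1ccccc1 | intermediate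
12 | (13R)-13-hydroxy-1-[2,4,6-tris(benzyloxy)phenyl]hexadec-15-en-1-one | C=CC[C@H](O)CCCCCCCCCCCC(=O)c1c(OCc2ccccc2)cc(OCc2ccccc2)cc1OCc1ccccc1 | intermediate
13 | (13S)-13-hydroxy-1-(2,4,6-trihydroxyphenyl)hexadecan-1-one | CCC[C@H](O)CCCCCCCCCCCC(=O)c1c(O)cc(O)cc1O | target

## Step count and least certain steps

Total step count: 7. Longest linear sequence: 6 steps (steps 1, 3, 4, 5, 6, 7 from 1, or steps 2 to 7 from 4).

**Step 6 (key step).** The most likely failures are incomplete dehydrogenation of the long lipophilic alcohol, acetyl transfer from 10 to the primary hydroxyl under carbonate, base-mediated aldol reactions of the transient aldehyde, and erosion of facial selectivity at 100 °C, since the only source of induction is the ligand. The fallback sets out from 9 and comes back at 12. Compound 9 would be oxidised with Dess–Martin periodinane and pyridine to the aldehyde 11, now isolated. Compound 11 would then be treated at −78 °C in Et2O with (−)-B-allyldiisopinocampheylborane, (−)-Ipc2B(allyl), made from (−)-Ipc2BOMe and allylmagnesium bromide, followed by ethanolamine work-up (Brown allylation). This reagent is expected to attack the si face of an unbranched aldehyde and so give the (13R) alcohol 12. The disconnection is kept, but the catalytic redox-neutral process is replaced by stoichiometric reagent control at the aldehyde level. No new compound is made on this way (entry F0 below).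

**Step 7.** Three processes could interfere: palladium-mediated migration of the C15=C16 double bond toward C13 before saturation, which through the enol would convert the carbinol into a ketone and erase the stereocentre; hydrogenolytic over-reduction of the aryl ketone; and slow cleavage of the crowded ortho benzyl ethers. The fallback sets out from 12 and comes back at 13, separating the two tasks and avoiding a metal hydride. The olefin would first be reduced with diimide (2-nitrobenzenesulfonyl hydrazide, Et3N, CH2Cl2, rt) to give (13S)-13-hydroxy-1-[2,4,6-tris(benzyloxy)phenyl]hexadecan-1-one F1. The benzyl ethers of F1 would then be cleaved without any reductant using BCl3 and pentamethylbenzene as cation scavenger in CH2Cl2 at −78 °C, giving 13.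

**Step 1.** Hydrogen chloride and phosphorus chlorides are present throughout, so acid-promoted loss of a benzyl group from an ether ortho to the new iminium or formyl group can occur, assisted by the neighbouring carbonyl; a second formylation of the still electron-rich ring is the other risk. The fallback sets out from 1 and comes back at 3, and it introduces the formyl group through an aryl anion under non-acidic conditions. Compound 1 would be monobrominated with N-bromosuccinimide in CH2Cl2 at −20 °C to give 2-bromo-1,3,5-tris(benzyloxy)benzene F2. Bromine–lithium exchange of F2 with n-BuLi in THF at −78 °C, which is much faster than deprotonation of a benzylic methylene, would give [2,4,6-tris(benzyloxy)phenyl]lithium F3. Quenching F3 with DMF, followed by aqueous NH4Cl, would give 3.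

**Step 3.** Wurtz-type homocoupling during magnesium insertion and hydride transfer from the β-methylene of 6 to the crowded aldehyde (reduction in place of addition) would lower the amount of 7. The fallback sets out from 3 and comes back at 8, so it also replaces step 4. Commercial dodec-11-yn-1-ol F4 would be silylated (TBSCl, imidazole) to tert-butyl(dodec-11-yn-1-yloxy)dimethylsilane F5. F5 would be deprotonated with n-BuLi in THF at −78 °C and added to 3; an acetylide has no β-hydrogen to transfer and is small. This would give 13-(tert-butyldimethylsilyloxy)-1-[2,4,6-tris(benzyloxy)phenyl]tridec-2-yn-1-ol F6. Oxidation of F6 with MnO2 in CH2Cl2 would give 13-(tert-butyldimethylsilyloxy)-1-[2,4,6-tris(benzyloxy)phenyl]tridec-2-yn-1-one F7. Hydrogenation of the triple bond of F7 over Pd/C poisoned with diphenyl sulfide (H2, EtOAc, rt), conditions under which benzyl ethers and aryl ketones are retained, would give 8.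

## Further compounds

F0 | step 6 | none | none
F1 | step 7 | (13S)-13-hydroxy-1-[2,4,6-tris(benzyloxy)phenyl]hexadecan-1-one | CCC[C@H](O)CCCCCCCCCCCC(=O)c1c(OCc2ccccc2)cc(OCc2ccccc2)cc1OCc1ccccc1
F2 | step 1 | 2-bromo-1,3,5-tris(benzyloxy)benzene | Brc1c(OCc2ccccc2)cc(OCc2ccccc2)cc1OCc1ccccc1
F3 | step 1 | [2,4,6-tris(benzyloxy)phenyl]lithium (formed in the flask) | [Li]c1c(OCc2ccccc2)cc(OCc2ccccc2)cc1OCc1ccccc1
F4 | step 3 | dodec-11-yn-1-ol | C#CCCCCCCCCCCO
F5 | step 3 | tert-butyl(dodec-11-yn-1-yloxy)dimethylsilane | C#CCCCCCCCCCCO[Si](C)(C)C(C)(C)C
F6 | step 3 | 13-(tert-butyldimethylsilyloxy)-1-[2,4,6-tris(benzyloxy)phenyl]tridec-2-yn-1-ol (racemic) | CC(C)(C)[Si](C)(C)OCCCCCCCCCCC#CC(O)c1c(OCc2ccccc2)cc(OCc2ccccc2)cc1OCc1ccccc1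
F7 | step 3 | 13-(tert-butyldimethylsilyloxy)-1-[2,4,6-tris(benzyloxy)phenyl]tridec-2-yn-1-one | CC(C)(C)[Si](C)(C)OCCCCCCCCCCC#CC(=O)c1c(OCc2ccccc2)cc(OCc2ccccc2)cc1OCc1ccccc1
A1 | alternative 1 | (13S)-13-(tert-butyldimethylsilyloxy)-1-[2-hydroxy-4,6-bis(methoxymethoxy)phenyl]hexadecan-1-one | CCC[C@H](O[Si](C)(C)C(C)(C)C)CCCCCCCCCCCC(=O)c1c(O)cc(OCOC)cc1OCOC
A2 | alternative 1 | 2-hydroxy-4,6-bis(methoxymethoxy)benzaldehyde | O=Cc1c(O)cc(OCOC)cc1OCOC
A3 | alternative 1 | (S)-tert-butyldimethyl(pentadec-14-en-4-yloxy)silane | CCC[C@H](O[Si](C)(C)C(C)(C)C)CCCCCCCCCC=C
A4 | alternative 2 | (13S)-13-(tert-butyldimethylsilyloxy)-1-[2,4,6-tris(benzyloxy)phenyl]hexadecan-1-one | CCC[C@H](O[Si](C)(C)C(C)(C)C)CCCCCCCCCCCC(=O)c1c(OCc2ccccc2)cc(OCc2ccccc2)cc1OCc1ccccc1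
A5 | alternative 2 | 1,3-dioxoisoindolin-2-yl 12-oxo-12-[2,4,6-tris(benzyloxy)phenyl]dodecanoate | O=C(ON1C(=O)c2ccccc2C1=O)CCCCCCCCCCC(=O)c1c(OCc2ccccc2)cc(OCc2ccccc2)cc1OCc1ccccc1
A6 | alternative 2 | 1,3-dioxoisoindolin-2-yl (3S)-3-(tert-butyldimethylsilyloxy)hexanoate | CCC[C@H](O[Si](C)(C)C(C)(C)C)CC(=O)ON1C(=O)c2ccccc2C1=O
A7 | alternative 3 | (4S)-16-oxo-16-[2,4,6-tris(benzyloxy)phenyl]hexadecan-4-yl benzoate | CCC[C@H](OC(=O)c1ccccc1)CCCCCCCCCCCC(=O)c1c(OCc2ccccc2)cc(OCc2ccccc2)cc1OCc1ccccc1
A8 | alternative 3 | 1-[2,4,6-tris(benzyloxy)phenyl]dodec-11-en-1-one | C=CCCCCCCCCCC(=O)c1c(OCc2ccccc2)cc(OCc2ccccc2)cc1OCc1ccccc1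
A9 | alternative 3 | 1-bromobutyl benzoate (racemic) | CCCC(Br)OC(=O)c1ccccc1
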